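## Analysis of the target

Thelephenol (9) is a 2,4'-dihydroxydiphenylmethane built from two phenol rings and two sp3 carbons. Ring A (C1–C6) bears the hydroxymethyl carbon C7 at C1, Br at C3, OH at C4 and the bridge carbon C7' at C5; ring B (C1'–C6') bears C7' at C1', Br at C3' and C5', and OH at C4'. There is no stereocentre, stereogenic axis or double-bond geometry, so nothing has to be set in that respect.

The sensitive unit is the p-hydroxybenzyl alcohol (C4–OH with C1–C7–OH), which ionises to a p-quinone methide in acid and, as the phenoxide, on warming. The three C–Br bonds rule out Pd(0), organolithium and dissolving-metal chemistry and can migrate in strong acid, and C7' is doubly activated towards oxidants.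

The difficulty is selectivity, not size. Linking two phenols through CH2 is phenol–formaldehyde resin chemistry, which normally ends in statistical oligomers, and the two halves of 9 are nearly alike.

The feature that invites the strategy is that all six ortho/para positions of the two phenols are filled: C3, C3' and C5' by bromine, and C1, C5 and C1' by C7 and C7'. Both sp3 carbons stand where, and at the oxidation level at which, formaldehyde (2) enters a phenol. Removing C7 and C7' as two molecules of 2 leaves 2-bromophenol (1) with just two free positions (C5 ortho, C1 para) and 2,6-dibromophenol (4) with just one (C1'). The bromines of the target therefore act as its own blocking groups. The two bromines flanking C4'–OH also make that hydroxyl about two pK units more acidic than C4–OH, a difference that can decide which ring acts as the nucleophile.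

## Retrosynthetic reasoning

**Disconnection 1, C1–C7 (9 ⇒ 8 + 2).** The hydroxymethyl group is the most labile part of 9, so it is cut first and made last. In 8, C1 is the only free ortho/para position of either ring, so a base-mediated hydroxymethylation has no regiochemical choice. The gain is twofold. No step before the last has to tolerate a p-hydroxybenzyl alcohol, so the key step may be run hot, and ring A needs no pre-installed, redox-adjusted C1 substituent. The forward reaction must stop at the alcohol stage and not condense further.

**Disconnection 2, C5–C7' and C7'–C1' together (8 ⇒ 1 + 2 + 4).** Both bonds of the bridge carbon are cut at once, which takes 8 back to two commodity bromophenols and 2. Cutting only one of them would leave a benzylic building block that has to be bought or made at the right oxidation level. The forward reaction has to join three components in the order ring A–CH2–ring B, avoid the two symmetrical diarylmethanes, and stop after one linkage. Named by its key step and precursors alone, a one-pot amine-relayed stitching of two bromophenols with formaldehyde, this plan is not the benzylation that would be drawn first.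

**Choice of polarity and relay (8 ⇐ 7 ⇐ 6 + 4; 6 ⇐ 5 ⇐ 1 + 2 + 3).**
- Ring A is made the electrophile, as o-quinone methide 6, and ring B the nucleophile, because 4 can form a C–C bond only at C1'.
- The reverse polarity would ask ring A to choose between its ortho and para carbons.
- 6 is reached from Mannich base 5. Dimethylamine (3) carries 2 to the ortho carbon of 1 through the O–H···N hydrogen bond, holds the CH2 unit in a stable form until 1 and 2 are consumed, and then leaves as a gas.
- Addition of the phenoxide of 4 gives dienone adduct 7, which tautomerises to 8.
- The open para carbon of ring A in 5 and 8 is protected by acidity. With 4 in excess over all base, only dibromophenoxide-type anions exist in the pot, and among these only 4 has a free position.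

## Alternatives that were turned down

**Alternative 1: (the textbook route)**
- Disconnection: C5–C7' only, with ring B as the benzylic electrophile.
- Forward key step: acid-promoted Friedel–Crafts benzylation of methyl 3-bromo-4-hydroxybenzoate A1 with 3,5-dibromo-4-hydroxybenzyl alcohol A2 to give ester A3, followed by hydride reduction to 9.
- Why turned down:
  - C1 of ring A must carry an acceptor, because a free CH2OH there would ionise faster than that of A2.
  - The attacked carbon C5 is then meta to two acceptors, and the cation from A2 carries two meta bromines. Two deactivated partners call for strong acid and heat, the conditions under which bromine ortho to a phenol OH can migrate or be lost.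
  - The step forms one C–C bond only.
  - Both C1 units must be bought pre-installed at different oxidation levels.
  - An ester reduction in the presence of two acidic OH groups is added.

**Alternative 2: (biomimetic)**
- Disconnection: C5–C7' again, but between two unprotected hydroxybenzyl units.
- Forward key step: p-quinone methide A4, generated from A2, is captured at C5 by 3-bromo-4-hydroxybenzyl alcohol A5 to give 9 directly.
- Why turned down:
  - A5 is itself a p-hydroxybenzyl alcohol with one bromine fewer than A2, so in acid or hot base it ionises more readily than A2. It then attacks its own kind to give homodimer A6 and higher oligomers.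
  - Cross-selectivity would need A2 to be converted first into a derivative with a better leaving group.
  - Capture at the benzylic or phenolic oxygen of A5 competes.
  - Both partners have to be made by reduction of the commercial aldehydes, so the apparent single step is really three, for the same bond as Alternative 1.

**Alternative 3: (bromine last)**
- Disconnection: the three C–Br bonds, after a bromine-free skeleton.
- Forward key step: self-condensation of 4-hydroxybenzyl alcohol A7 to dimer A8, then exhaustive ortho-tribromination.
- Why turned down:
  - Without the bromines, A7 and A8 have two and three free ortho positions and a quinone-methide-forming terminus, so step growth cannot be stopped at the dimer.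
  - Electrophilic bromine attacks phenols at the para ipso carbon as well. At C1 this expels 2, at C1' it cleaves the bridge, and the HBr formed converts C7–OH into the bromide.
  - This plan discards the very blocking groups that make the skeleton controllable.

Key step: step 1

Remark on the chemistry: the SMILES holds no stereocentre, so 9 is achiral and the demand for a single enantiomer is met by any sample.

## Route

**Step 1**
Reactants: 1 2-bromophenol; 2 formaldehyde (as paraformaldehyde); 3 dimethylamine; 4 2,6-dibromophenol
Product: 8 2-bromo-6-[(3,5-dibromo-4-hydroxyphenyl)methyl]phenol, via Mannich base 5 (not isolated), via o-quinone methide 6 (not isolated), via dienone adduct 7 (not isolated)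
Conditions: (CH2O)n (1.0 equiv), Me2NH (2 M in THF, 1.05 equiv), toluene, 70 °C, sealed; evaporate volatiles; then 4 (3 equiv), Bu3N (1 equiv), o-xylene, 145 °C, N2 sweep; aq. citric acid work-up, excess 4 distilled off
Reagents that add atoms: formaldehyde 2 (as paraformaldehyde), C=O
Why: The first stage is a phenolic Mannich reaction in which 2 and 3 form the aminol/iminium pair and the O–H···N hydrogen bond of 1 delivers it to the free ortho carbon, so that 5 forms with loss of water. On heating, 5 loses 3 through its zwitterion (retro-Michael, E1cB type) to give the o-quinone methide 6, and the gaseous amine is swept out, which makes this stage irreversible in practice. The phenoxide of 4 adds to the exocyclic CH2 of 6 through its para carbon, its only unsubstituted ortho/para position, and adduct 7 rearomatises to 8 by proton shift. The closest known reaction type is the C-alkylation of phenols, indoles and 1,3-dicarbonyl compounds with phenolic Mannich bases by elimination–addition. O-attack of the hindered phenoxide also occurs but is reversible, because 2,6-dibromophenoxide is a good leaving group from an o-hydroxybenzyl ether, so the material should funnel into the C–C bond. Cross-selectivity is secured by the sequence, since 1 and 2 are consumed and volatile formaldehyde equivalents are stripped before 4 enters, so neither symmetrical diarylmethane has a path. Over-alkylation at the open para carbon of ring A is held back by acidity gating, since 4 is about two pK units more acidic than the ring A hydroxyl of 5 and 8 and is kept in excess over all base, so only dibromophenoxide-type anions are populated and only 4 among them has a free carbon. No ring is closed and no stereocentre is formed.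

**Step 2**
Reactants: 8 2-bromo-6-[(3,5-dibromo-4-hydroxyphenyl)methyl]phenol; 2 formaldehyde (as 37% aqueous solution)
Product: 9 thelephenol, 2-bromo-6-[(3,5-dibromo-4-hydroxyphenyl)methyl]-4-(hydroxymethyl)phenol
Conditions: 37% aq. CH2O (5 equiv), NaOH (2.5 equiv), H2O–THF, 25–35 °C, N2; then AcOH to pH 5, 0 °C
Reagents that add atoms: formaldehyde 2 (37% aqueous), C=O
Why: This is a Lederer–Manasse hydroxymethylation in which the ring A phenoxide of 8 adds to formaldehyde through its para carbon C1, the only free ortho/para position left in the molecule, while the ring B phenoxide has no free carbon and can only form hemiformals that fall apart on work-up. Low temperature, excess 2 and a buffered cold acidification should keep the new p-hydroxybenzyl alcohol from ionising to its quinone methide, and the C–Br bonds and C7' are inert to these conditions.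

## Compound list

1 | 2-bromophenol | Oc1ccccc1Br | starting material
2 | formaldehyde (paraformaldehyde in step 1, formalin in step 2) | C=O | starting material
3 | dimethylamine (relay amine) | CNC | starting material
4 | 2,6-dibromophenol | Oc1c(Br)cccc1Br | starting material
5 | 2-bromo-6-[(dimethylamino)methyl]phenol (Mannich base) | CN(C)Cc1cccc(Br)c1O | intermediate
6 | 2-bromo-6-methylidenecyclohexa-2,4-dien-1-one (o-quinone methide) | C=C1C=CC=C(Br)C1=O | intermediate
7 | 2,6-dibromo-4-[(3-bromo-2-hydroxyphenyl)methyl]cyclohexa-2,5-dien-1-one (dienone adduct) | O=C1C(Br)=CC(Cc2cccc(Br)c2O)C=C1Br | intermediate
8 | 2-bromo-6-[(3,5-dibromo-4-hydroxyphenyl)methyl]phenol | Oc1c(Br)cccc1Cc1cc(Br)c(O)c(Br)c1 | intermediate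
9 | thelephenol, 2-bromo-6-[(3,5-dibromo-4-hydroxyphenyl)methyl]-4-(hydroxymethyl)phenol | OCc1cc(Br)c(O)c(Cc2cc(Br)c(O)c(Br)c2)c1 | target

## Step count and least certain steps

Total step count: 2. Longest linear sequence: 2.

The route has only two steps, so both are listed. The two stages of the key step are treated separately because they can fail independently.

**Step 1 (key step), second stage.**
- What may go wrong:
  - Loss of the amine from the bromine-bearing Mannich base may be slow.
  - The o-quinone methide may then be consumed by self-addition.
  - Neutral ring A phenols may attack it once the phenoxide buffer thins out, which gives over-alkylation at the open para carbon.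
- Fallback (from 1, returning at 8):
  - The bridge carbon is taken from a ring B aldehyde, and the last bond to it is a C–H bond.
  - 1, 3,5-dibromo-4-hydroxybenzaldehyde F3 and phenylboronic acid (cat. Cl3CCO2H, toluene, water separator) undergo the boronic-acid-templated ortho-hydroxyalkylation. This gives racemic 8-bromo-4-(3,5-dibromo-4-hydroxyphenyl)-2-phenyl-4H-1,3,2-benzodioxaborinine F4.
  - Ionic hydrogenation (Et3SiH, BF3·OEt2, CH2Cl2) then gives 8.
  - The silane is a far better trap for the benzylic cation than any arene present, so oligomerisation cannot compete.

**Step 1 (key step), first stage.**
- What may go wrong: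
  - Hydrogen-bond delivery is a preference and not a lock, so aminomethylation at the para carbon of 1 or double aminomethylation may compete.
  - Incomplete removal of formaldehyde equivalents would later link two molecules of 4.
- Fallback (from 1, returning at 6 and so at 8):
  - 1 is condensed with 2 and phenylboronic acid (cat. propionic acid, toluene, water separator).
  - Boron binds the phenol oxygen and can deliver formaldehyde to the ortho carbon only, giving 8-bromo-2-phenyl-4H-1,3,2-benzodioxaborinine F1.
  - Transesterification with propane-1,3-diol frees 3-bromo-2-hydroxybenzyl alcohol F2.
  - F2 is heated with 4 and Bu3N at 160–180 °C, where it loses water to 6.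

**Step 2.**
- What may go wrong:
  - The bromophenoxide is a modest nucleophile, so conversion may be slow.
  - If the mixture is warmed to compensate, the product may ionise to its p-quinone methide and condense with unreacted 8.
  - Ionisation can also occur if the acidification overshoots.
- Fallback (from 8, returning at 9):
  - The carbon is introduced at the aldehyde level, which cannot ionise.
  - Duff formylation (hexamethylenetetramine, TFA, 80 °C; aq. HCl) at the same single free para carbon gives 3-bromo-5-[(3,5-dibromo-4-hydroxyphenyl)methyl]-4-hydroxybenzaldehyde F5.
  - NaBH4 (MeOH–THF, 0 °C) then gives 9.

## Further compounds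

F1 | step 1 | 8-bromo-2-phenyl-4H-1,3,2-benzodioxaborinine | Brc1cccc2COB(Oc12)c1ccccc1
F2 | step 1 | 3-bromo-2-hydroxybenzyl alcohol | OCc1cccc(Br)c1O
F3 | step 1 | 3,5-dibromo-4-hydroxybenzaldehyde | O=Cc1cc(Br)c(O)c(Br)c1
F4 | step 1 | 8-bromo-4-(3,5-dibromo-4-hydroxyphenyl)-2-phenyl-4H-1,3,2-benzodioxaborinine (racemic) | Brc1cccc2C(OB(Oc12)c1ccccc1)c1cc(Br)c(O)c(Br)c1
F5 | step 2 | 3-bromo-5-[(3,5-dibromo-4-hydroxyphenyl)methyl]-4-hydroxybenzaldehyde | O=Cc1cc(Br)c(O)c(Cc2cc(Br)c(O)c(Br)c2)c1
A1 | alternative 1 | methyl 3-bromo-4-hydroxybenzoate | COC(=O)c1ccc(O)c(Br)c1
A2 | alternative 1 | 3,5-dibromo-4-hydroxybenzyl alcohol | OCc1cc(Br)c(O)c(Br)c1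
A3 | alternative 1 | methyl 3-bromo-5-[(3,5-dibromo-4-hydroxyphenyl)methyl]-4-hydroxybenzoate | COC(=O)c1cc(Br)c(O)c(Cc2cc(Br)c(O)c(Br)c2)c1
A4 | alternative 2 | 2,6-dibromo-4-methylidenecyclohexa-2,5-dien-1-one | C=C1C=C(Br)C(=O)C(Br)=C1
A5 | alternative 2 | 3-bromo-4-hydroxybenzyl alcohol | OCc1ccc(O)c(Br)c1
A6 | alternative 2 | 2-bromo-6-[(3-bromo-4-hydroxyphenyl)methyl]-4-(hydroxymethyl)phenol | OCc1cc(Br)c(O)c(Cc2ccc(O)c(Br)c2)c1
A7 | alternative 3 | 4-hydroxybenzyl alcohol | OCc1ccc(O)cc1
A8 | alternative 3 | 4-(hydroxymethyl)-2-[(4-hydroxyphenyl)methyl]phenol | OCc1ccc(O)c(Cc2ccc(O)cc2)c1
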